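## Retrosynthetic overview
1. The quinone ring is made last, by para-oxidation of the only free phenol of a (3S)-2'-hydroxy-3',4',6,7-tetramethoxyisoflavan.
2. That phenol comes from reductive opening of the C11a–O bond of a (6aS,11aS)-pterocarpan. The dihydrofuran ring of the pterocarpan is closed by the 2'-OMe oxygen attacking C4 of an activated cis-isoflavan-4-ol with loss of its methyl group, so no protecting group is needed.
3. C3 (and C4) are set in one operation from the flat isoflavone by asymmetric transfer hydrogenation with dynamic kinetic resolution.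
4. The isoflavone comes from a flavanone by oxidative 2→3 aryl shift, the flavanone from a 2'-hydroxychalcone by oxa-Michael closure, and the chalcone from an acetophenone and a benzaldehyde.
5. Ring order: both arenes are bought. Pyran ring C is formed first and the dihydrofuran ring second (then opened again). Ring B becomes the quinone last.

Assumption: the stereocentre in the given SMILES reads as (3S). Isoflavonoid numbering is used (ring A = chroman arene, ring B = 3-aryl/quinone ring).

## Route

Step 1
Reactants: 1 2'-hydroxy-4',5'-dimethoxyacetophenone; 2 2,3,4-trimethoxybenzaldehyde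
Product: 4 (±)-2',3',4',6,7-pentamethoxyflavanone, via chalcone 3 (not isolated)
Conditions: pyrrolidine (0.3 equiv), AcOH (0.3 equiv), EtOH, reflux, 24 h; 4 crystallises on cooling
Reagents that add atoms: none
Why: Amine-catalysed Claisen–Schmidt condensation gives chalcone 3, whose 2'-phenol closes ring C by reversible 6-endo oxa-Michael addition (the laboratory counterpart of chalcone isomerase); C2 forms racemic, which is harmless because step 2 destroys it.

Step 2
Reactants: 4 (±)-2',3',4',6,7-pentamethoxyflavanone
Product: 6 2',3',4',6,7-pentamethoxyisoflavone, via C3-iodane 5 (not isolated)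
Conditions: PhI(OH)OTs (1.2 equiv), MeCN, reflux, 2 h
Reagents that add atoms: none
Why: Hypervalent-iodine oxidative 1,2-aryl migration (the counterpart of isoflavone synthase): the enol of 4 is iodanylated at C3 trans to the aryl group, the p-methoxy-activated aryl ring shifts from C2 to C3 antiperiplanar to the departing PhI while O1 carries the charge at C2, and loss of H3 gives the chromone, the oxidisable p-methoxyphenol of ring A being masked as the ring ether.

Step 3
Reactants: 6 2',3',4',6,7-pentamethoxyisoflavone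
Product: 8 (3S,4S)-2',3',4',6,7-pentamethoxyisoflavan-4-ol, via isoflavanone 7 (not isolated)
Conditions: RuCl[(S,S)-TsDPEN](p-cymene) (2 mol %), HCO2H/Et3N (1:1, 6 equiv), EtOAc, 40 °C
Reagents that add atoms: none
Why: Noyori–Ikariya asymmetric transfer hydrogenation cascade with dynamic kinetic resolution: Ru–H adds 1,4 to the chromone to give 7, which racemises through its enol in the amine buffer, and the (S,S)-catalyst reduces only (3S)-7 from the face anti to the aryl group to the 4S carbinol (same sense as 4-chromanone to (S)-chroman-4-ol), which fixes C3 as S and the ring substituents as cis.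

Step 4
Reactants: 8 (3S,4S)-2',3',4',6,7-pentamethoxyisoflavan-4-ol
Product: 11 (6aS,11aS)-2,3,9,10-tetramethoxypterocarpan, via trans-4-bromide 9 (not isolated), via methyloxonium bromide 10 (not isolated)
Conditions: PPh3 (1.3 equiv), CBr4 (1.4 equiv), 2,6-di-tert-butylpyridine (0.3 equiv), CH2Cl2 (0.05 M), −20 °C → rt
Reagents that add atoms: none
Why: Proposed new method: Appel activation inverts the cis-alcohol to the trans-bromide 9, in whose trans-diaxial half-chair the 2'-OMe oxygen lies antiperiplanar to C4–Br while H3 is syn to Br and cannot leave by anti-E2, so MeO-5 neighbouring-group displacement at the O1/7-OMe-stabilised benzylic carbon gives the cis-fused oxonium 10, which bromide dealkylates at once by SN2 at CH3 to 11 and MeBr; only the one OMe of five that can reach C4 is unmasked, C3 becomes C6a with unchanged geometry, C11a is held cis by the ring fusion, and the hindered pyridine traps any HBr so that a trace of isoflav-3-ene cannot be reprotonated and erode the ee; the closest known reaction types are methoxy participation with dealkylation in solvolysis of 2-(o-anisyl)ethyl sulfonates, demethylative halocyclisation of o-allyl- and o-alkynylanisoles to (dihydro)benzofurans, and the acid closure of 2'-hydroxyisoflavan-4-ols to pterocarpans (the laboratory form of pterocarpan synthase).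

Step 5
Reactants: 11 (6aS,11aS)-2,3,9,10-tetramethoxypterocarpan
Product: 13 target, via 2'-hydroxyisoflavan 12 (not isolated)
Conditions: H2 (1 atm), 10% Pd/C, DMF, rt; N2 purge, filter off Pd/C; Co(salen) (10 mol %), O2 (1 atm), rt
Reagents that add atoms: dioxygen, O=O
Why: Catalytic hydrogenolysis of the doubly activated benzylic C11a–O bond opens the dihydrofuran ring (counterpart of pterocarpan reductase) without touching C6a, which becomes C3 (S), and the freed 2,6-disubstituted phenol 12, the only free OH in the molecule, is then oxidised at its open para position by Co(salen)-catalysed aerobic phenol-to-p-quinone oxidation, while the fully etherified ring A and the stereocentre are untouched in the neutral medium.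

## Compound list
1 | 2'-hydroxy-4',5'-dimethoxyacetophenone | CC(=O)c1cc(OC)c(OC)cc1O | starting material
2 | 2,3,4-trimethoxybenzaldehyde | COc1ccc(C=O)c(OC)c1OC | starting material
3 | (E)-2'-hydroxy-2,3,4,4',5'-pentamethoxychalcone | COc1ccc(/C=C/C(=O)c2cc(OC)c(OC)cc2O)c(OC)c1OC | intermediate
4 | (±)-2',3',4',6,7-pentamethoxyflavanone | COc1ccc(C2CC(=O)c3cc(OC)c(OC)cc3O2)c(OC)c1OC | intermediate
5 | (±)-trans-3-[phenyl(tosyloxy)-λ3-iodanyl]-2',3',4',6,7-pentamethoxyflavanone | COc1ccc(C2Oc3cc(OC)c(OC)cc3C(=O)C2I(OS(=O)(=O)c2ccc(C)cc2)c2ccccc2)c(OC)c1OC | intermediate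
6 | 2',3',4',6,7-pentamethoxyisoflavone | COc1ccc(-c2coc3cc(OC)c(OC)cc3c2=O)c(OC)c1OC | intermediate
7 | (±)-2',3',4',6,7-pentamethoxyisoflavanone | COc1ccc(C2COc3cc(OC)c(OC)cc3C2=O)c(OC)c1OC | intermediate
8 | (3S,4S)-2',3',4',6,7-pentamethoxyisoflavan-4-ol (cis) | COc1ccc([C@H]2COc3cc(OC)c(OC)cc3[C@H]2O)c(OC)c1OC | intermediate
9 | (3S,4R)-4-bromo-2',3',4',6,7-pentamethoxyisoflavan (trans) | COc1ccc([C@H]2COc3cc(OC)c(OC)cc3[C@@H]2Br)c(OC)c1OC | intermediate
10 | (6aS,11aS)-2,3,9,10-tetramethoxy-11-methylpterocarpan-11-ium bromide | COc1ccc2c(c1OC)[O+](C)[C@@H]3c4cc(OC)c(OC)cc4OC[C@H]23.[Br-] | intermediate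
11 | (6aS,11aS)-2,3,9,10-tetramethoxypterocarpan | COc1ccc2c(c1OC)O[C@@H]3c4cc(OC)c(OC)cc4OC[C@H]23 | intermediate
12 | (3S)-2'-hydroxy-3',4',6,7-tetramethoxyisoflavan | COc1ccc([C@H]2COc3cc(OC)c(OC)cc3C2)c(O)c1OC | intermediate
13 | 5-[(3S)-6,7-dimethoxychroman-3-yl]-2,3-dimethoxy-1,4-benzoquinone | COC1=C(OC)C(=O)C([C@H]2COc3cc(OC)c(OC)cc3C2)=CC1=O | target

## Step count
Total step count: 5. Longest linear sequence: 5 (1 and 2 are joined in step 1).

## Steps most likely to fail

**Step 4 is the most likely to fail.** Bromide 9 may lose HBr to the isoflav-3-ene, the benzylic carbon may be captured by phosphine, or the methyl transfer may be too slow. The fallback gives up the methyl-transfer closure and carries the 2'-oxygen as a benzyl ether. It sets out from 2 and comes back at 12.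
- Chelation-controlled cleavage of the ortho-methoxy group of 2 (BCl3, CH2Cl2, 0 °C) gives 2-hydroxy-3,4-dimethoxybenzaldehyde F1. Benzylation (BnBr, K2CO3, DMF) gives 2-benzyloxy-3,4-dimethoxybenzaldehyde F2.
- With 1 under the conditions of step 1, F2 passes through (E)-2-benzyloxy-2'-hydroxy-3,4,4',5'-pentaoxygenated chalcone F3 to (±)-2'-benzyloxy-3',4',6,7-tetramethoxyflavanone F4.
- The conditions of step 2 take F4 through the 2'-benzyloxy C3-iodane F5 to 2'-benzyloxy-3',4',6,7-tetramethoxyisoflavone F6.
- The conditions of step 3 take F6 through (±)-2'-benzyloxy-3',4',6,7-tetramethoxyisoflavanone F7 to (3S,4S)-2'-benzyloxy-3',4',6,7-tetramethoxyisoflavan-4-ol F8.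
- Hydrogenolysis of F8 (H2, Pd/C, EtOH–AcOH) removes the benzyl group and the benzylic C4–OH together and gives 12. This is oxidised as in the second half of step 5.

**Step 2 is next.** The trimethoxyphenyl ring may be attacked by the iodine(III) reagent to give a diaryliodonium salt, or 4 may simply be dehydrogenated to the flavone. The fallback replaces the rearrangement by a cross-coupling. It sets out from 1 and comes back at 6.
- Condensation of 1 with DMF dimethyl acetal (toluene, 90 °C) gives (E)-3-(dimethylamino)-1-(2-hydroxy-4,5-dimethoxyphenyl)prop-2-en-1-one F9.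
- Iodine (CHCl3, rt) closes and iodinates it to 3-iodo-6,7-dimethoxychromen-4-one F10.
- Suzuki–Miyaura coupling with commercial 2,3,4-trimethoxyphenylboronic acid (Pd(dppf)Cl2, K2CO3, dioxane–H2O, 80 °C) gives 6.

**Step 5 is third.** It joins two reactions without purification. The cobalt oxidation may give para C–C coupling (diphenoquinone) or stall on this hindered phenol. Step 3 rests on an established reaction type and ranks below it. The fallback brings in the second oxygen through nitrogen instead of a radical oxidation. It sets out from 12 and comes back at 13.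
- Azo coupling of the phenolate of 12 at its only open activated position with diazotised sulfanilic acid (aq NaOH, 0 °C) gives (3S)-2'-hydroxy-3',4',6,7-tetramethoxy-5'-(4-sulfophenylazo)isoflavan F11.
- Reduction with Na2S2O4 gives (3S)-5'-amino-2'-hydroxy-3',4',6,7-tetramethoxyisoflavan F12.
- Oxidation of this p-aminophenol with FeCl3 in dilute HCl, with hydrolysis of the quinone imine, gives 13.

## Further compounds
F1 | step 4 | 2-hydroxy-3,4-dimethoxybenzaldehyde | COc1ccc(C=O)c(O)c1OC
F2 | step 4 | 2-benzyloxy-3,4-dimethoxybenzaldehyde | COc1ccc(C=O)c(OCc2ccccc2)c1OC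
F3 | step 4 | (E)-2-benzyloxy-2'-hydroxy-3,4,4',5'-tetramethoxychalcone | COc1ccc(/C=C/C(=O)c2cc(OC)c(OC)cc2O)c(OCc2ccccc2)c1OC
F4 | step 4 | (±)-2'-benzyloxy-3',4',6,7-tetramethoxyflavanone | COc1ccc(C2CC(=O)c3cc(OC)c(OC)cc3O2)c(OCc2ccccc2)c1OC
F5 | step 4 | (±)-trans-2'-benzyloxy-3-[phenyl(tosyloxy)-λ3-iodanyl]-3',4',6,7-tetramethoxyflavanone | COc1ccc(C2Oc3cc(OC)c(OC)cc3C(=O)C2I(OS(=O)(=O)c2ccc(C)cc2)c2ccccc2)c(OCc2ccccc2)c1OC
F6 | step 4 | 2'-benzyloxy-3',4',6,7-tetramethoxyisoflavone | COc1ccc(-c2coc3cc(OC)c(OC)cc3c2=O)c(OCc2ccccc2)c1OC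
F7 | step 4 | (±)-2'-benzyloxy-3',4',6,7-tetramethoxyisoflavanone | COc1ccc(C2COc3cc(OC)c(OC)cc3C2=O)c(OCc2ccccc2)c1OC
F8 | step 4 | (3S,4S)-2'-benzyloxy-3',4',6,7-tetramethoxyisoflavan-4-ol | COc1ccc([C@H]2COc3cc(OC)c(OC)cc3[C@H]2O)c(OCc2ccccc2)c1OC
F9 | step 2 | (E)-3-(dimethylamino)-1-(2-hydroxy-4,5-dimethoxyphenyl)prop-2-en-1-one | CN(C)/C=C/C(=O)c1cc(OC)c(OC)cc1O
F10 | step 2 | 3-iodo-6,7-dimethoxychromen-4-one | COc1cc2occ(I)c(=O)c2cc1OC
F11 | step 5 | (3S)-2'-hydroxy-3',4',6,7-tetramethoxy-5'-(4-sulfophenylazo)isoflavan | COc1c(/N=N/c2ccc(S(=O)(=O)O)cc2)cc([C@H]2COc3cc(OC)c(OC)cc3C2)c(O)c1OC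
F12 | step 5 | (3S)-5'-amino-2'-hydroxy-3',4',6,7-tetramethoxyisoflavan | COc1c(N)cc([C@H]2COc3cc(OC)c(OC)cc3C2)c(O)c1OC
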